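**Plan**

- Numbering: ring A is the carbocycle C1–C6 (C1 quaternary, C2 ketone, C3 side chain, C4 enol, C5 acyl-bearing, C6 ether-bearing). Ring B is the dimethylpyranone on C5/C6. Ring C is the lactone that masks O4 and the acid until late.
- Cuts, last bond first: C1–prenyl (dearomative allylation), C1–CH2 of lavandulyl (Negishi), the C5–C(=O) bond of ring B (Friedel–Crafts), O6–CH(CH3) (Mitsunobu), the benzylic C–H of the side chain (conjugate reduction), the Pechmann bonds.
- Enabling feature: ring B is O6–CH(CH3)–CH(CH3)–C(=O)–C5, a 3-aryloxy-2-methylbutanoyl chain hung on O6 whose carbonyl carbon reaches C5, ortho to O6, through a six-membered transition state.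
- Forward order: ring C (coumarin), chain on O6, side-chain centre, ring B, bromine then lavandulyl at C1, ring C opened, prenyl at C1 with dearomatisation of ring A, acid.
- Stereochemistry: ring B methyls from (S)-3-hydroxybutanoate (anti methylation, then inversion at the carbinol gives cis); side-chain centre from ligand-controlled CuH reduction; lavandulyl centre from resolved (S)-lavandulol; C1 from Pd2(dba)3 with a chiral ligand.

Key step: step 7

Assumption 1: the ligand enantiomer written in step 5 is the one taken to lead to 4R; the sense of induction would be checked on first use and the mirror-image ligand taken if required. The ligand in step 14 is defined as the enantiomer that leads to R at C1, with the sense of induction again checked on first use.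
Assumption 2: Candida antarctica lipase B is taken to acetylate (R)-lavandulol faster, and tert-butyl prenyl carbonate is taken as a purchasable reagent.

**Route**

Step 1
Reactants: 1 phloroglucinol; 2 ethyl 3-oxohexanoate
Product: 3 5,7-dihydroxy-4-propyl-2H-chromen-2-one
Conditions: conc. H2SO4, 0 °C to rt
Reagents that add atoms: none
Why: Pechmann condensation, in which acid-catalysed transesterification and ring closure of the β-keto ester onto the symmetrical triphenol can give only the 4-propylcoumarin with hydroxyls at C5 and C7, and no stereocentre is formed.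

Step 2
Reactants: 4 tert-butyl (S)-3-hydroxybutanoate
Product: 6 tert-butyl (2S,3S)-3-hydroxy-2-methylbutanoate, via dilithium alkoxide-enolate 5 (not isolated)
Conditions: LiN(i-Pr)2 (2.2 equiv), THF, −78 to −20 °C; MeI, DMPU, −78 to −10 °C; H2O
Reagents that add atoms: iodomethane, CI
Why: Fráter–Seebach alkylation, in which the chelated dilithium alkoxide-enolate is methylated on the face anti to the C3 methyl group, which sets C2 as S and should give the anti (2S,3S) ester.

Step 3
Reactants: 3 5,7-dihydroxy-4-propyl-2H-chromen-2-one; 6 tert-butyl (2S,3S)-3-hydroxy-2-methylbutanoate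
Product: 7 tert-butyl (2S,3R)-3-[(5-hydroxy-2-oxo-4-propyl-2H-chromen-7-yl)oxy]-2-methylbutanoate
Conditions: PPh3, DIAD, THF, 0 °C to rt (3 in slight excess, DIAD added slowly)
Reagents that add atoms: none
Why: Mitsunobu etherification, in which the 7-OH of the coumarin (O6 of ring A), the more acidic and less hindered phenol because the 5-OH is buttressed by the peri propyl group, displaces the activated carbinol oxygen by SN2 with inversion, turning C3 of the butanoate from S to R while C2 is untouched, so that the chain carries the syn arrangement that becomes the cis pair of ring B.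

Step 4
Reactants: 7 tert-butyl (2S,3R)-3-[(5-hydroxy-2-oxo-4-propyl-2H-chromen-7-yl)oxy]-2-methylbutanoate
Product: 8 tert-butyl (2S,3R)-2-methyl-3-({2-oxo-4-propyl-5-[tri(propan-2-yl)silyloxy]-2H-chromen-7-yl}oxy)butanoate
Conditions: i-Pr3SiCl, imidazole, DMF, rt to 40 °C
Reagents that add atoms: chlorotri(propan-2-yl)silane, CC(C)[Si](Cl)(C(C)C)C(C)C
Why: Imidazole-promoted silylation of the remaining phenol (O2 of ring A) is routine, leaves the tert-butyl ester and the pyranone untouched, and supplies the bulky group that later shields C1.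

Step 5
Reactants: 8 tert-butyl (2S,3R)-2-methyl-3-({2-oxo-4-propyl-5-[tri(propan-2-yl)silyloxy]-2H-chromen-7-yl}oxy)butanoate
Product: 9 tert-butyl (2S,3R)-2-methyl-3-({(4R)-2-oxo-4-propyl-5-[tri(propan-2-yl)silyloxy]-3,4-dihydro-2H-chromen-7-yl}oxy)butanoate
Conditions: Cu(OAc)2·H2O (cat.), (S)-DTBM-SEGPHOS (cat.), (EtO)2MeSiH (1.2 equiv), t-BuOH, toluene, 0 °C to rt
Reagents that add atoms: none
Why: CuH-catalysed asymmetric conjugate reduction of a 4-substituted coumarin, in which the bisphosphine-bound CuH delivers hydride to one face of C4 and the resulting enolate is protonated by tert-butanol, so that the ligand sets the new centre as 4R while the isolated ester, the silyl ether and the distant stereodiad are not affected and the limited amount of silane spares the lactone carbonyl.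

Step 6
Reactants: 9 tert-butyl (2S,3R)-2-methyl-3-({(4R)-2-oxo-4-propyl-5-[tri(propan-2-yl)silyloxy]-3,4-dihydro-2H-chromen-7-yl}oxy)butanoate
Product: 10 (2S,3R)-2-methyl-3-({(4R)-2-oxo-4-propyl-5-[tri(propan-2-yl)silyloxy]-3,4-dihydro-2H-chromen-7-yl}oxy)butanoic acid
Conditions: CF3CO2H, CH2Cl2, 0 °C to rt
Reagents that add atoms: none
Why: Acidolysis of the tert-butyl ester by E1-type loss of 2-methylpropene frees the acid without touching the aryl silyl ether, the aryl ester of ring C or the alkyl aryl ether, and uses no base that could epimerise C2 of the chain.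

Step 7
Reactants: 10 (2S,3R)-2-methyl-3-({(4R)-2-oxo-4-propyl-5-[tri(propan-2-yl)silyloxy]-3,4-dihydro-2H-chromen-7-yl}oxy)butanoic acid
Product: 12 (4R,8R,9S)-8,9-dimethyl-4-propyl-5-[tri(propan-2-yl)silyloxy]-3,4,8,9-tetrahydro-2H,10H-pyrano[2,3-f]chromene-2,10-dione, via acid chloride 11 (not isolated)
Conditions: (COCl)2, DMF (cat.), CH2Cl2, 0 °C to rt, evaporate; SnCl4 (1.2 equiv), CH2Cl2, −78 to −40 °C; cold aq. NaHCO3
Reagents that add atoms: none
Why: The acid chloride is ionised by SnCl4 to an acylium ion that attacks C5, the ring A carbon ortho to the ether oxygen O6 and para to the silyloxy group, and loss of a proton restores the arene; this is the intramolecular Friedel–Crafts acylation by which 3-aryloxyalkanoyl chlorides are converted into chroman-4-ones. Ring B closes as a six-membered ring in a 6-exo-dig sense with respect to the acylium C≡O bond, the aryl–C(=O) bond being the only skeletal bond formed. No stereocentre is created, since both methyl-bearing carbons are already in the chain and lie outside the bond-forming atoms. The step needs site selectivity between C5 and C1, both ortho to O6; the tri(propan-2-yl)silyl group on O2 shields C1, and the prior attachment of the chain to O6 fixes which ring atom carries the ring oxygen and which the carbonyl. It also needs retention of the cis stereodiad, which the absence of base and the low temperature should secure against enolisation of the new ketone and β-elimination of the phenol. Any C1-acylated isomer would not be lost, because it converges with the main series once both O2 and O4 are free after step 13.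

Step 8
Reactants: 12 (4R,8R,9S)-8,9-dimethyl-4-propyl-5-[tri(propan-2-yl)silyloxy]-3,4,8,9-tetrahydro-2H,10H-pyrano[2,3-f]chromene-2,10-dione
Product: 13 (4R,8R,9S)-5-hydroxy-8,9-dimethyl-4-propyl-3,4,8,9-tetrahydro-2H,10H-pyrano[2,3-f]chromene-2,10-dione
Conditions: Bu4NF, AcOH (1:1), THF, 0 °C
Reagents that add atoms: none
Why: Fluoride-mediated cleavage of the aryl silyl ether, buffered with acetic acid so that the phenoxide cannot open ring C or epimerise the ketone α-carbon, frees O2–H and unblocks C1.

Step 9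
Reactants: 13 (4R,8R,9S)-5-hydroxy-8,9-dimethyl-4-propyl-3,4,8,9-tetrahydro-2H,10H-pyrano[2,3-f]chromene-2,10-dione
Product: 14 (4R,8R,9S)-6-bromo-5-hydroxy-8,9-dimethyl-4-propyl-3,4,8,9-tetrahydro-2H,10H-pyrano[2,3-f]chromene-2,10-dione
Conditions: NBS (1.0 equiv), CH2Cl2, −20 to 0 °C
Reagents that add atoms: N-bromosuccinimide, O=C1CCC(=O)N1Br
Why: Electrophilic aromatic bromination of a phenol, for which C1 is the only unsubstituted ring A carbon and lies ortho to the free O2–H and to O6, so that one equivalent of NBS at low temperature should give a single bromophenol.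

Step 10
Reactants: 15 racemic lavandulol
Product: 16 (S)-lavandulol, (2S)-5-methyl-2-(prop-1-en-2-yl)hex-4-en-1-ol
Conditions: Novozym 435 (immobilised Candida antarctica lipase B), vinyl acetate, hexane, rt, run past half conversion; chromatography
Reagents that add atoms: none
Why: Lipase-catalysed kinetic resolution by transesterification, in which the enzyme acetylates the (R)-alcohol faster, so that running past half conversion should leave (S)-lavandulol, whose configuration is that of the lavandulyl centre of the target.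

Step 11
Reactants: 16 (S)-lavandulol
Product: 17 (S)-lavandulyl iodide, (3S)-3-(iodomethyl)-2,6-dimethylhepta-1,5-diene
Conditions: I2, PPh3, imidazole, CH2Cl2, 0 °C to rt
Reagents that add atoms: iodine, II
Why: Appel iodination of a primary alcohol by SN2 displacement of the oxyphosphonium group, in which the stereocentre is the neighbouring carbon and is not involved.

Step 12
Reactants: 14 (4R,8R,9S)-6-bromo-5-hydroxy-8,9-dimethyl-4-propyl-3,4,8,9-tetrahydro-2H,10H-pyrano[2,3-f]chromene-2,10-dione; 17 (S)-lavandulyl iodide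
Product: 19 (4R,8R,9S)-5-hydroxy-8,9-dimethyl-6-[(2R)-5-methyl-2-(prop-1-en-2-yl)hex-4-en-1-yl]-4-propyl-3,4,8,9-tetrahydro-2H,10H-pyrano[2,3-f]chromene-2,10-dione, via lavandulylzinc iodide 18 (not isolated)
Conditions: 17, Zn dust (activated with BrCH2CH2Br and Me3SiCl), LiCl, THF, 40 °C; then 18 (2.3 equiv) added slowly to 14, Pd(OAc)2 (cat.), SPhos (cat.), THF, rt to 45 °C; aq. NH4Cl
Reagents that add atoms: none
Why: Negishi sp2–sp3 cross-coupling, in which zinc inserts into the primary C–I bond and zerovalent palladium carrying the bulky biarylphosphine adds oxidatively to the hindered C1–Br bond, transmetalates with the alkylzinc iodide and eliminates reductively faster than β-hydride loss; the first equivalent of the zinc reagent is spent in converting the phenol into ArOZnI, and the lactone, the ketone and the β-stereocentre of the zinc reagent are not touched.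

Step 13
Reactants: 19 (4R,8R,9S)-5-hydroxy-8,9-dimethyl-6-[(2R)-5-methyl-2-(prop-1-en-2-yl)hex-4-en-1-yl]-4-propyl-3,4,8,9-tetrahydro-2H,10H-pyrano[2,3-f]chromene-2,10-dione
Product: 20 methyl (3R)-3-{(2R,3S)-5,7-dihydroxy-2,3-dimethyl-8-[(2R)-5-methyl-2-(prop-1-en-2-yl)hex-4-en-1-yl]-4-oxo-3,4-dihydro-2H-chromen-6-yl}hexanoate
Conditions: Et3N (0.5 equiv), MeOH, 0 °C to rt; AcOH, concentrate below 30 °C, use at once
Reagents that add atoms: methanol, CO
Why: Base-catalysed transesterification (methanolysis) of the aryl ester of ring C, whose leaving phenoxide O4 is stabilised by the ortho ketone, gives the methyl ester and frees O4–H, while prior ionisation of the para-acyl phenol O2–H deactivates the ring B α-carbon towards epimerisation and the absence of acid spares the lavandulyl alkenes.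

Step 14
Reactants: 20 methyl (3R)-3-{(2R,3S)-5,7-dihydroxy-2,3-dimethyl-8-[(2R)-5-methyl-2-(prop-1-en-2-yl)hex-4-en-1-yl]-4-oxo-3,4-dihydro-2H-chromen-6-yl}hexanoate
Product: 21 methyl (3R)-3-{(2R,3S,8R)-5-hydroxy-2,3-dimethyl-8-[(2R)-5-methyl-2-(prop-1-en-2-yl)hex-4-en-1-yl]-8-(3-methylbut-2-en-1-yl)-4,7-dioxo-3,4,7,8-tetrahydro-2H-chromen-6-yl}hexanoate
Conditions: tert-butyl prenyl carbonate (1.1 equiv), Pd2(dba)3 (cat.), DACH-phenyl Trost ligand (cat., enantiomer giving the required C1 configuration), THF, 0 °C to rt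
Reagents that add atoms: tert-butyl (3-methylbut-2-en-1-yl) carbonate, CC(C)=CCOC(=O)OC(C)(C)C
Why: Tsuji–Trost allylic alkylation used as a dearomatisation of an acylphloroglucinol-type phenol, in which the tert-butoxide released on ionisation of the carbonate deprotonates the phenol, reversible O-prenylation funnels into C-attack on the unsubstituted terminus of the π-prenyl palladium complex, C1 (primary alkyl) reacts in preference to C3 (branched alkyl), and the chiral ligand differentiates the two faces of ring A so that the new quaternary C1 is R and the product is a stable enolised β-diketone.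

Step 15
Reactants: 21 methyl (3R)-3-{(2R,3S,8R)-5-hydroxy-2,3-dimethyl-8-[(2R)-5-methyl-2-(prop-1-en-2-yl)hex-4-en-1-yl]-8-(3-methylbut-2-en-1-yl)-4,7-dioxo-3,4,7,8-tetrahydro-2H-chromen-6-yl}hexanoate
Product: 22 (3R)-3-{(2R,3S,8R)-5-hydroxy-2,3-dimethyl-8-[(2R)-5-methyl-2-(prop-1-en-2-yl)hex-4-en-1-yl]-8-(3-methylbut-2-en-1-yl)-4,7-dioxo-3,4,7,8-tetrahydro-2H-chromen-6-yl}hexanoic acid (CNP0266113.2)
Conditions: LiOH, THF/H2O, 0 °C to rt; 1 M HCl to pH 3 at 0 °C
Reagents that add atoms: lithium hydroxide, [Li+].[OH-]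
Why: Saponification of the methyl ester, in which the acidic enol is ionised first and the resulting delocalised anion protects the ring A ketone and the ring B α-carbon from hydroxide and from epimerisation at 0 °C, so that brief cold acidification should release the target acid.

**Compound list**

1 | phloroglucinol (benzene-1,3,5-triol) | Oc1cc(O)cc(O)c1 | starting material
2 | ethyl 3-oxohexanoate | CCCC(=O)CC(=O)OCC | starting material
3 | 5,7-dihydroxy-4-propyl-2H-chromen-2-one | CCCC1=CC(=O)Oc2cc(O)cc(O)c12 | intermediate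
4 | tert-butyl (S)-3-hydroxybutanoate | CC(C)(C)OC(=O)C[C@H](C)O | starting material
5 | dilithium alkoxide-enolate of 4 (chelated, formed in the flask) | CC(C)(C)O/C(O[Li])=C/[C@H](C)O[Li] | intermediate
6 | tert-butyl (2S,3S)-3-hydroxy-2-methylbutanoate | CC(C)(C)OC(=O)[C@@H](C)[C@H](C)O | intermediate
7 | tert-butyl (2S,3R)-3-[(5-hydroxy-2-oxo-4-propyl-2H-chromen-7-yl)oxy]-2-methylbutanoate | CC(C)(C)OC(=O)[C@@H](C)[C@@H](C)Oc1cc(O)c2c(c1)OC(=O)C=C2CCC | intermediate
8 | tert-butyl (2S,3R)-2-methyl-3-({2-oxo-4-propyl-5-[tri(propan-2-yl)silyloxy]-2H-chromen-7-yl}oxy)butanoate | CC(C)(C)OC(=O)[C@@H](C)[C@@H](C)Oc1cc(O[Si](C(C)C)(C(C)C)C(C)C)c2c(c1)OC(=O)C=C2CCC | intermediate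
9 | tert-butyl (2S,3R)-2-methyl-3-({(4R)-2-oxo-4-propyl-5-[tri(propan-2-yl)silyloxy]-3,4-dihydro-2H-chromen-7-yl}oxy)butanoate | CC(C)(C)OC(=O)[C@@H](C)[C@@H](C)Oc1cc(O[Si](C(C)C)(C(C)C)C(C)C)c2c(c1)OC(=O)C[C@H]2CCC | intermediate
10 | (2S,3R)-2-methyl-3-({(4R)-2-oxo-4-propyl-5-[tri(propan-2-yl)silyloxy]-3,4-dihydro-2H-chromen-7-yl}oxy)butanoic acid | OC(=O)[C@@H](C)[C@@H](C)Oc1cc(O[Si](C(C)C)(C(C)C)C(C)C)c2c(c1)OC(=O)C[C@H]2CCC | intermediate
11 | (2S,3R)-2-methyl-3-({(4R)-2-oxo-4-propyl-5-[tri(propan-2-yl)silyloxy]-3,4-dihydro-2H-chromen-7-yl}oxy)butanoyl chloride | ClC(=O)[C@@H](C)[C@@H](C)Oc1cc(O[Si](C(C)C)(C(C)C)C(C)C)c2c(c1)OC(=O)C[C@H]2CCC | intermediate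
12 | (4R,8R,9S)-8,9-dimethyl-4-propyl-5-[tri(propan-2-yl)silyloxy]-3,4,8,9-tetrahydro-2H,10H-pyrano[2,3-f]chromene-2,10-dione | CC(C)[Si](Oc1cc2O[C@H](C)[C@H](C)C(=O)c2c2OC(=O)C[C@@H](CCC)c12)(C(C)C)C(C)C | intermediate
13 | (4R,8R,9S)-5-hydroxy-8,9-dimethyl-4-propyl-3,4,8,9-tetrahydro-2H,10H-pyrano[2,3-f]chromene-2,10-dione | Oc1cc2O[C@H](C)[C@H](C)C(=O)c2c2OC(=O)C[C@@H](CCC)c12 | intermediate
14 | (4R,8R,9S)-6-bromo-5-hydroxy-8,9-dimethyl-4-propyl-3,4,8,9-tetrahydro-2H,10H-pyrano[2,3-f]chromene-2,10-dione | Oc1c(Br)c2O[C@H](C)[C@H](C)C(=O)c2c2OC(=O)C[C@@H](CCC)c12 | intermediate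
15 | racemic lavandulol, 5-methyl-2-(prop-1-en-2-yl)hex-4-en-1-ol | C=C(C)C(CO)CC=C(C)C | starting material
16 | (S)-lavandulol, (2S)-5-methyl-2-(prop-1-en-2-yl)hex-4-en-1-ol | C=C(C)[C@H](CC=C(C)C)CO | intermediate
17 | (S)-lavandulyl iodide, (3S)-3-(iodomethyl)-2,6-dimethylhepta-1,5-diene | C=C(C)[C@H](CC=C(C)C)CI | intermediate
18 | [(2S)-5-methyl-2-(prop-1-en-2-yl)hex-4-en-1-yl]zinc iodide | C=C(C)[C@H](CC=C(C)C)C[Zn]I | intermediate
19 | (4R,8R,9S)-5-hydroxy-8,9-dimethyl-6-[(2R)-5-methyl-2-(prop-1-en-2-yl)hex-4-en-1-yl]-4-propyl-3,4,8,9-tetrahydro-2H,10H-pyrano[2,3-f]chromene-2,10-dione | Oc1c(C[C@@H](CC=C(C)C)C(C)=C)c2O[C@H](C)[C@H](C)C(=O)c2c2OC(=O)C[C@@H](CCC)c12 | intermediate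
20 | methyl (3R)-3-{(2R,3S)-5,7-dihydroxy-2,3-dimethyl-8-[(2R)-5-methyl-2-(prop-1-en-2-yl)hex-4-en-1-yl]-4-oxo-3,4-dihydro-2H-chromen-6-yl}hexanoate | Oc1c(C[C@@H](CC=C(C)C)C(C)=C)c2O[C@H](C)[C@H](C)C(=O)c2c(O)c1[C@H](CCC)CC(=O)OC | intermediate
21 | methyl (3R)-3-{(2R,3S,8R)-5-hydroxy-2,3-dimethyl-8-[(2R)-5-methyl-2-(prop-1-en-2-yl)hex-4-en-1-yl]-8-(3-methylbut-2-en-1-yl)-4,7-dioxo-3,4,7,8-tetrahydro-2H-chromen-6-yl}hexanoate | C=C(C)[C@H](CC=C(C)C)C[C@@]1(CC=C(C)C)C(=O)C([C@H](CCC)CC(=O)OC)=C(O)C2=C1O[C@H](C)[C@H](C)C2=O | intermediate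
22 | (3R)-3-{(2R,3S,8R)-5-hydroxy-2,3-dimethyl-8-[(2R)-5-methyl-2-(prop-1-en-2-yl)hex-4-en-1-yl]-8-(3-methylbut-2-en-1-yl)-4,7-dioxo-3,4,7,8-tetrahydro-2H-chromen-6-yl}hexanoic acid | C=C(C)[C@H](CC=C(C)C)C[C@@]1(CC=C(C)C)C(=O)C([C@H](CCC)CC(=O)O)=C(O)C2=C1O[C@H](C)[C@H](C)C2=O | target

**Step count and risks**

Total step count: 15. Longest linear sequence: 12 steps from phloroglucinol (steps 1, 3 to 9, 12 to 15).

Most likely to fail, step 14: the ligand may not discriminate the two faces of ring A well enough at C1, and attack through oxygen or at C3 may compete. The fallback gives up catalyst control for separation. It sets out from 20, which is alkylated without a metal catalyst (prenyl bromide, NaOMe, MeOH, 0 °C, the classical dearomative C-prenylation of an acylphloroglucinol dianion). This should give 21 together with its C1 epimer, methyl (3R)-3-{(2R,3S,8S)-5-hydroxy-2,3-dimethyl-8-[(2R)-5-methyl-2-(prop-1-en-2-yl)hex-4-en-1-yl]-8-(3-methylbut-2-en-1-yl)-4,7-dioxo-3,4,7,8-tetrahydro-2H-chromen-6-yl}hexanoate F1. The four other stereocentres make the two diastereomers, so they would be separated by preparative chromatography, and the fallback comes back to the route at 21.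

Second, step 5: hydride transfer to the congested C4, next to the silyloxy group, may be slow or poorly face-selective, and the aryl lactone may be reduced further. The fallback sets the centre by C–C bond formation instead of hydride delivery. It sets out from 1 and 6. Phloroglucinol 1 is condensed with ethyl propiolate (ZnCl2, 90 °C) to 5,7-dihydroxy-2H-chromen-2-one F2. Mitsunobu coupling with 6 under the conditions of step 3 gives tert-butyl (2S,3R)-3-[(5-hydroxy-2-oxo-2H-chromen-7-yl)oxy]-2-methylbutanoate F3. Silylation as in step 4 gives tert-butyl (2S,3R)-2-methyl-3-({2-oxo-5-[tri(propan-2-yl)silyloxy]-2H-chromen-7-yl}oxy)butanoate F4. Copper-catalysed asymmetric conjugate addition of n-PrMgBr (CuBr·SMe2, chiral ferrocenyl bisphosphine of the Josiphos family, t-BuOMe, −72 °C) then forms the C4–propyl bond and the stereocentre together, and the fallback comes back to the route at 9.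

Third, step 3: the activated β-hydroxy ester may undergo E2 elimination to the angelate, and the wrong phenol may be etherified. The fallback replaces activation of the alcohol in the presence of the phenol by a preformed strained electrophile. It sets out from 6 and 3. Acidolysis of 6 (CF3CO2H, CH2Cl2) gives (2S,3S)-3-hydroxy-2-methylbutanoic acid F5. Carboxyl activation (PhSO2Cl, pyridine, 0 °C) closes it with retention to the trans lactone (3S,4S)-3,4-dimethyloxetan-2-one F6. The 7-phenoxide of 3 (K2CO3, one equivalent, DMF, rt), a weakly basic nucleophile, should open F6 at C4 by alkyl–oxygen cleavage with inversion to (2S,3R)-3-[(5-hydroxy-2-oxo-4-propyl-2H-chromen-7-yl)oxy]-2-methylbutanoic acid F7. Esterification with tert-butyl 2,2,2-trichloroacetimidate (CH2Cl2, rt) brings the fallback back to the route at 7.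

**Further compounds**

F1 | step 14 | methyl (3R)-3-{(2R,3S,8S)-5-hydroxy-2,3-dimethyl-8-[(2R)-5-methyl-2-(prop-1-en-2-yl)hex-4-en-1-yl]-8-(3-methylbut-2-en-1-yl)-4,7-dioxo-3,4,7,8-tetrahydro-2H-chromen-6-yl}hexanoate | C=C(C)[C@H](CC=C(C)C)C[C@]1(CC=C(C)C)C(=O)C([C@H](CCC)CC(=O)OC)=C(O)C2=C1O[C@H](C)[C@H](C)C2=O
F2 | step 5 | 5,7-dihydroxy-2H-chromen-2-one | O=C1C=Cc2c(O)cc(O)cc2O1
F3 | step 5 | tert-butyl (2S,3R)-3-[(5-hydroxy-2-oxo-2H-chromen-7-yl)oxy]-2-methylbutanoate | CC(C)(C)OC(=O)[C@@H](C)[C@@H](C)Oc1cc(O)c2c(c1)OC(=O)C=C2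
F4 | step 5 | tert-butyl (2S,3R)-2-methyl-3-({2-oxo-5-[tri(propan-2-yl)silyloxy]-2H-chromen-7-yl}oxy)butanoate | CC(C)(C)OC(=O)[C@@H](C)[C@@H](C)Oc1cc(O[Si](C(C)C)(C(C)C)C(C)C)c2c(c1)OC(=O)C=C2
F5 | step 3 | (2S,3S)-3-hydroxy-2-methylbutanoic acid | OC(=O)[C@@H](C)[C@H](C)O
F6 | step 3 | (3S,4S)-3,4-dimethyloxetan-2-one | O=C1[C@@H](C)[C@H](C)O1
F7 | step 3 | (2S,3R)-3-[(5-hydroxy-2-oxo-4-propyl-2H-chromen-7-yl)oxy]-2-methylbutanoic acid | OC(=O)[C@@H](C)[C@@H](C)Oc1cc(O)c2c(c1)OC(=O)C=C2CCC
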